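Does the average chain in this flask reach 10.0 units by 5.0 min, and how long is it then?

all flasks: free monomer 40 mM

| charge | pre-initiator | remark | time |
|---|---|---|---|
| Monday's | 10 mol% | run made earlier |  |
| flask | 5 mol% |  | 5.0 min |

- Monday's (time / s: monomer in chains / %, free monomer / %): 10.0: 1.2, 98.5; 20.0: 4.4, 95.7; 30.0: 10.9, 90.6; 40.0: 18.9, 82.1; 50.0: 26.5, 72.0; 60.0: 35.2, 63.3

(scatter of a reading: 0.5 percentage points)

* whether the average number of monomer units in a chain (chains begun, living or dead) reaches 10 by 5.0 min (no / yes)
* average number of monomer units in a chain (chains begun, living or dead) at 5.0 min

- the average divides the monomer in chains by the number of chains begun, living and dead together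
- the analysis behind the earlier runs scatters by 0.5 percentage points, standard deviation
- the earlier runs do not show the number of chains; that part of a forecast is a guess
- no earlier run changes the charge of pre-initiator; that part of a forecast is a guess

Take first the main step by itself: free monomer adds to chains, and each unit of pre-initiator begins one chain. The flask charges c(pre-initiator) = 2.00 mM, and c(free monomer) divided by that charge gives 20.0, the full-conversion length: the average once the whole charge has begun chains and all free monomer sits in them. The average equals this length times the fraction in chains, divided by the fraction of the charge begun, so 10.0 units needs half of the free monomer in chains if the whole charge has begun.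

Monday's run supplies a rate. Late in that run ln c(free monomer) falls steadily, at 0.0129 s⁻¹ as read, which looks pseudo-first-order over these last readings. This flask has half of Monday's loading, and taking the constant in proportion to the loading, which is a guess, gives 0.00644 s⁻¹.

Add the start-up. Monday's slope reads 0.00288 s⁻¹ early, less than the late reading, so that run starts slowly. As a rough allowance for this flask, counting the halved constant from 60.0 s puts an estimated 78.7% in chains and gives an estimated average of 15.7.

The rest is unseen, since Monday ends with 63.3% free: charge that never begins a chain raises the number, and a stop in free monomer lowers it.

The forecast says yes and 15, between 9 and 22, slightly below this reckoning, noting that “chain number is a guess”.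

The flask gives yes, with an average of 17.1 at 5.0 min.

    free monomer + initiator → living end + monomer in chains (k = 1.28 L mol⁻¹ s⁻¹)
    free monomer + living end → monomer in chains + living end, rate k2*[living end]*[free monomer] (k = 11.3 L mol⁻¹ s⁻¹)
    monomer in chains + living end → free monomer + living end, rate k3*[living end] as long as [monomer in chains] is above zero (k = 0.129 s⁻¹)
    initiator → spent initiator (k = 0.00710 s⁻¹)
    pre-initiator → initiator (k = 0.0214 s⁻¹)

At 5.00 min the flask makes monomer in chains 1.03 times as fast as it uses it up, each step taken net, against 1.52 times at 2.35 min, and free monomer stands at 29.3% then and at 28.5% at 50.0 min. The full-conversion length times 70.7% in chains gives 14.1, and dividing by the 82.9% of the charge standing as living ends returns 17.1; Monday's flask, with its length of 10.0 and 35.2% in chains at 60.0 s, gives 3.52 units with its whole charge counted as begun.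

Readings and results are simulated for an exercise; noise was put on by code.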